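## Retrosynthetic overview

1. Target 17 ⇐ 16 by O-demethylation; 16 ⇐ 13: the 2-pyranone is made last, by C–O bond formation only (O2 insertion into the C2′–C3′ bond of a 2,3-dihydroxy-4-methoxyphenyl ring, then lactonisation; proposed new one-flask step).
2. 13 ⇐ 11: the carbocycle is closed by cationic Friedel–Crafts attack of the veratryl ring on the benzylic carbinol carbon (C1–C8a), which sets C1 trans to C2.
3. 11 ⇐ 8 + 2: the C1–C2 bond and the C2 configuration come from an Evans syn-aldol; the auxiliary is then cleaved.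
4. 8 ⇐ 5 ⇐ 3 + 4: C3=C4 from a Stobbe condensation of veratraldehyde with di-tert-butyl succinate; 2 ⇐ 1 by catechol ketalisation.
5. Ring order: dihydronaphthalene carbocycle (step 6), then 2-pyranone (step 7).

Assumption: 2,3-dihydroxy-4-methoxybenzaldehyde (1) is bought as a catalogue aldehyde; locants of 12–17 follow the 1,2-dihydronaphthalene-2,3-dicarboxylic acid numbering (primed locants = pendant ring).

## Route

Step 1
Reactants: 1 2,3-dihydroxy-4-methoxybenzaldehyde
Product: 2 7-methoxy-2,2-diphenyl-1,3-benzodioxole-4-carbaldehyde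
Conditions: Ph2CCl2 (1.5 equiv), neat, 170 °C, 20 min, N2 sweep
Reagents that add atoms: dichlorodiphenylmethane, ClC(Cl)(c1ccccc1)c1ccccc1
Why: Catechol ketalisation (diphenylmethylene acetal): the only free vicinal diol traps the reagent twice and HCl leaves as gas, which masks the acidic phenols for the enolate steps while O4 stays methylated.

Step 2
Reactants: 3 3,4-dimethoxybenzaldehyde; 4 di-tert-butyl succinate
Product: 5 (E)-3-(tert-butoxycarbonyl)-4-(3,4-dimethoxyphenyl)but-3-enoic acid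
Conditions: t-BuOK (1.3 equiv), t-BuOH, reflux; then 1 M HCl, 0 °C
Reagents that add atoms: none
Why: Stobbe condensation: the succinate enolate adds to the aldehyde, the alkoxide lactonises on the distal ester and E1cB opening gives the (E)-alkylidene half-ester with the free acid on the saturated carbon (no stereocentre).

Step 3
Reactants: 5 (E)-3-(tert-butoxycarbonyl)-4-(3,4-dimethoxyphenyl)but-3-enoic acid; 6 (S)-4-benzyl-1,3-oxazolidin-2-one
Product: 8 tert-butyl (E)-2-{2-[(4S)-4-benzyl-2-oxo-1,3-oxazolidin-3-yl]-2-oxoethyl}-3-(3,4-dimethoxyphenyl)prop-2-enoate, via mixed pivalic anhydride 7 (not isolated)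
Conditions: PivCl, Et3N, THF, −20 °C; then LiCl, 6, −20 °C → rt
Reagents that add atoms: none
Why: N-Acylation of the Evans oxazolidinone through the mixed pivalic anhydride (LiCl/Et3N protocol); the benzylidene double bond stays where it is because styrene/acrylate conjugation is the thermodynamic position.

Step 4
Reactants: 8 tert-butyl (E)-2-{2-[(4S)-4-benzyl-2-oxo-1,3-oxazolidin-3-yl]-2-oxoethyl}-3-(3,4-dimethoxyphenyl)prop-2-enoate; 2 7-methoxy-2,2-diphenyl-1,3-benzodioxole-4-carbaldehyde
Product: 9 tert-butyl (2E,3S,4S)-3-{[(4S)-4-benzyl-2-oxo-1,3-oxazolidin-3-yl]carbonyl}-2-(3,4-dimethoxybenzylidene)-4-hydroxy-4-(7-methoxy-2,2-diphenyl-1,3-benzodioxol-4-yl)butanoate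
Conditions: n-Bu2BOTf (1.2 equiv), i-Pr2NEt (1.4 equiv), CH2Cl2, −78 → 0 °C; then 2, −78 → 0 °C; pH 7 buffer/MeOH/30% H2O2, 0 °C
Reagents that add atoms: none
Why: Evans syn-aldol reaction: the Z-boron enolate reacts at its α-carbon through a Zimmerman–Traxler chair on the face away from the benzyl group, which sets the α-carbon (3S here, the future C2 with the target's spatial arrangement) and the carbinol (4S, erased later), and minor diastereomers are removed by chromatography.

Step 5
Reactants: 9 tert-butyl (2E,3S,4S)-3-{[(4S)-4-benzyl-2-oxo-1,3-oxazolidin-3-yl]carbonyl}-2-(3,4-dimethoxybenzylidene)-4-hydroxy-4-(7-methoxy-2,2-diphenyl-1,3-benzodioxol-4-yl)butanoate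
Product: 11 (2S,3S)-2-[(E)-1-(tert-butoxycarbonyl)-2-(3,4-dimethoxyphenyl)ethenyl]-3-hydroxy-3-(7-methoxy-2,2-diphenyl-1,3-benzodioxol-4-yl)propanoic acid, via peroxy acid 10 (not isolated)
Conditions: LiOH (2 equiv), 30% H2O2 (4 equiv), THF/H2O 3:1, 0 °C; then aq. Na2SO3; 1 M HCl to pH 3
Reagents that add atoms: hydrogen peroxide, OO
Why: LiOOH hydrolysis of the N-acyl oxazolidinone (exocyclic cleavage by the α-effect nucleophile, percarboxylate reduced by sulfite); the hindered tert-butyl ester, the ketal and the α-stereocentre survive at 0 °C, and no free catechol is present yet.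

Step 6
Reactants: 11 (2S,3S)-2-[(E)-1-(tert-butoxycarbonyl)-2-(3,4-dimethoxyphenyl)ethenyl]-3-hydroxy-3-(7-methoxy-2,2-diphenyl-1,3-benzodioxol-4-yl)propanoic acid
Product: 13 (1R,2R)-1-(2,3-dihydroxy-4-methoxyphenyl)-6,7-dimethoxy-1,2-dihydronaphthalene-2,3-dicarboxylic acid, via cyclised tert-butyl ester ketal 12 (not isolated)
Conditions: TFA/CH2Cl2 1:4, 0 °C, 30 min; then TFA/H2O 9:1, rt → 40 °C, 3 h (Ar)
Reagents that add atoms: none
Why: Cationic Friedel–Crafts cyclodehydration: TFA ionises the benzylic alcohol to a cation stabilised by the ortho and para oxygens, and C6 of the cis-disposed veratryl ring (para to OMe) closes the six-membered ring so that the aryl group ends trans (pseudo-diaxial) to the C2 carboxyl, so C1 (R) is set by the untouched C2 centre; aqueous TFA then removes the tert-butyl ester and the diphenylmethylene ketal.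

Step 7
Reactants: 13 (1R,2R)-1-(2,3-dihydroxy-4-methoxyphenyl)-6,7-dimethoxy-1,2-dihydronaphthalene-2,3-dicarboxylic acid
Product: 16 (1R,2R)-1-(6-carboxy-2-oxo-2H-pyran-3-yl)-6,7-dimethoxy-1,2-dihydronaphthalene-2,3-dicarboxylic acid, via muconic anhydride 14 (not isolated), via 2-oxo diacid 15 (not isolated)
Conditions: Fe(OTf)3 (20 mol %), TPA [tris(2-pyridylmethyl)amine] (22 mol %), Et3N (4.5 equiv), O2 (1 atm), MeCN, 25 °C; then 4 M aq. HCl/dioxane, 60 °C
Reagents that add atoms: dioxygen, O=O; water, O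
Why: Proposed new method: the Fe(III)–TPA centre can chelate only the free 2′,3′-diol (O4′ and ring A are methylated), O2 attacks the electron-rich catecholate carbon and the Fe-bound alkylperoxide undergoes Criegee acyl migration, inserting O between C2′ and C3′ (intradiol cleavage, C–O bond formation) to give 2-methoxymuconic anhydride 14; aqueous HCl then hydrolyses the anhydride and the methyl enol ether to 2-oxo diacid 15, whose enol oxygen lactonises onto the cis-held C2′ carboxyl (second C–O bond, six-membered ring) to give the 3-substituted 2-pyranone-6-carboxylic acid with C1/C2 untouched; the closest known reaction types are the Fe(III)/TPA/O2 intradiol cleavage of simple catechols to muconic anhydrides and the acid lactonisation of 2-hydroxymuconate (oxalocrotonate) to 2-pyranone-6-carboxylic acid, but the one-flask ring contraction of a 3-alkoxycatechol to a 2-pyranone-6-carboxylic acid has not been shown.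

Step 8
Reactants: 16 (1R,2R)-1-(6-carboxy-2-oxo-2H-pyran-3-yl)-6,7-dimethoxy-1,2-dihydronaphthalene-2,3-dicarboxylic acid
Product: 17 (1R,2R)-1-(6-carboxy-2-oxo-2H-pyran-3-yl)-6,7-dihydroxy-1,2-dihydronaphthalene-2,3-dicarboxylic acid (CNP0420981.1)
Conditions: BBr3 (10 equiv), CH2Cl2, −78 °C → rt; then H2O, 0 °C
Reagents that add atoms: none
Why: Lewis-acid ether cleavage (BBr3 O-demethylation) of the two aryl methyl ethers; the carboxylic acids and the 2-pyranone are regenerated on aqueous work-up, and C1/C2 carry no leaving group and are not epimerised under these non-basic conditions.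

## Compound list

1 | 2,3-dihydroxy-4-methoxybenzaldehyde | O=Cc1ccc(OC)c(O)c1O | starting material
2 | 7-methoxy-2,2-diphenyl-1,3-benzodioxole-4-carbaldehyde | O=Cc1ccc(OC)c2OC(c3ccccc3)(c3ccccc3)Oc12 | intermediate
3 | 3,4-dimethoxybenzaldehyde (veratraldehyde) | COc1ccc(C=O)cc1OC | starting material
4 | di-tert-butyl succinate | CC(C)(C)OC(=O)CCC(=O)OC(C)(C)C | starting material
5 | (E)-3-(tert-butoxycarbonyl)-4-(3,4-dimethoxyphenyl)but-3-enoic acid | COc1ccc(/C=C(\CC(=O)O)C(=O)OC(C)(C)C)cc1OC | intermediate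
6 | (S)-4-benzyl-1,3-oxazolidin-2-one | O=C1OC[C@H](Cc2ccccc2)N1 | starting material
7 | (E)-3-(tert-butoxycarbonyl)-4-(3,4-dimethoxyphenyl)but-3-enoic pivalic anhydride | COc1ccc(/C=C(\CC(=O)OC(=O)C(C)(C)C)C(=O)OC(C)(C)C)cc1OC | intermediate
8 | tert-butyl (E)-2-{2-[(4S)-4-benzyl-2-oxo-1,3-oxazolidin-3-yl]-2-oxoethyl}-3-(3,4-dimethoxyphenyl)prop-2-enoate | COc1ccc(/C=C(\CC(=O)N2[C@@H](Cc3ccccc3)COC2=O)C(=O)OC(C)(C)C)cc1OC | intermediate
9 | tert-butyl (2E,3S,4S)-3-{[(4S)-4-benzyl-2-oxo-1,3-oxazolidin-3-yl]carbonyl}-2-(3,4-dimethoxybenzylidene)-4-hydroxy-4-(7-methoxy-2,2-diphenyl-1,3-benzodioxol-4-yl)butanoate | COc1ccc(/C=C(\[C@@H]([C@H](O)c2ccc(OC)c3OC(c4ccccc4)(c5ccccc5)Oc23)C(=O)N6[C@@H](Cc7ccccc7)COC6=O)C(=O)OC(C)(C)C)cc1OC | intermediate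
10 | (2S,3S)-2-[(E)-1-(tert-butoxycarbonyl)-2-(3,4-dimethoxyphenyl)ethenyl]-3-hydroxy-3-(7-methoxy-2,2-diphenyl-1,3-benzodioxol-4-yl)propaneperoxoic acid | COc1ccc(/C=C(\[C@@H]([C@H](O)c2ccc(OC)c3OC(c4ccccc4)(c5ccccc5)Oc23)C(=O)OO)C(=O)OC(C)(C)C)cc1OC | intermediate
11 | (2S,3S)-2-[(E)-1-(tert-butoxycarbonyl)-2-(3,4-dimethoxyphenyl)ethenyl]-3-hydroxy-3-(7-methoxy-2,2-diphenyl-1,3-benzodioxol-4-yl)propanoic acid | COc1ccc(/C=C(\[C@@H]([C@H](O)c2ccc(OC)c3OC(c4ccccc4)(c5ccccc5)Oc23)C(=O)O)C(=O)OC(C)(C)C)cc1OC | intermediate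
12 | (1R,2R)-3-(tert-butoxycarbonyl)-6,7-dimethoxy-1-(7-methoxy-2,2-diphenyl-1,3-benzodioxol-4-yl)-1,2-dihydronaphthalene-2-carboxylic acid | CC(C)(C)OC(=O)C1=Cc2cc(OC)c(OC)cc2[C@H](c2ccc(OC)c3OC(c4ccccc4)(c5ccccc5)Oc23)[C@H]1C(=O)O | intermediate
13 | (1R,2R)-1-(2,3-dihydroxy-4-methoxyphenyl)-6,7-dimethoxy-1,2-dihydronaphthalene-2,3-dicarboxylic acid | O=C(O)C1=Cc2cc(OC)c(OC)cc2[C@H](c2ccc(OC)c(O)c2O)[C@H]1C(=O)O | intermediate
14 | (1R,2R)-6,7-dimethoxy-1-(6-methoxy-2,7-dioxo-2,7-dihydrooxepin-3-yl)-1,2-dihydronaphthalene-2,3-dicarboxylic acid | O=C(O)C1=Cc2cc(OC)c(OC)cc2[C@H](C2=CC=C(OC)C(=O)OC2=O)[C@H]1C(=O)O | intermediate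
15 | (1R,2R)-1-[(1Z)-1,4-dicarboxy-4-oxobut-1-en-1-yl]-6,7-dimethoxy-1,2-dihydronaphthalene-2,3-dicarboxylic acid | O=C(O)C1=Cc2cc(OC)c(OC)cc2[C@H](/C(C(=O)O)=C/CC(=O)C(=O)O)[C@H]1C(=O)O | intermediate
16 | (1R,2R)-1-(6-carboxy-2-oxo-2H-pyran-3-yl)-6,7-dimethoxy-1,2-dihydronaphthalene-2,3-dicarboxylic acid | O=C(O)C1=Cc2cc(OC)c(OC)cc2[C@H](c2ccc(C(=O)O)oc2=O)[C@H]1C(=O)O | intermediate
17 | (1R,2R)-1-(6-carboxy-2-oxo-2H-pyran-3-yl)-6,7-dihydroxy-1,2-dihydronaphthalene-2,3-dicarboxylic acid | O=C(O)C1=Cc2cc(O)c(O)cc2[C@H](c2ccc(C(=O)O)oc2=O)[C@H]1C(=O)O | target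

## Step count and risks

Total steps: 8. Longest linear sequence: 7 (3 → 5 → 8 → 9 → 11 → 13 → 16 → 17); step 1 is a one-step side branch.

Steps most likely to fail:

Step 7 (the proposed new step). Possible failures are outer-sphere oxidation to a free o-quinone (which could tautomerise through C1–H and erode C1), extradiol or CO-loss products, poor turnover because the polycarboxylate product binds Fe(III), base/O2 dehydrogenation of the dihydronaphthalene, and butenolide instead of pyranone closure in the acid stage. The fallback uses known stoichiometric chemistry and a different mechanism. It sets out from 13: NaIO4 (aq. MeCN, 0 °C) oxidises the catechol to the o-quinone F1, and m-CPBA (CH2Cl2, 0 °C) then inserts oxygen between the two quinone carbonyls (Baeyer–Villiger oxidation of an o-quinone to a muconic anhydride). This comes back to the route at 14, which is taken through the aqueous HCl stage as written to 16.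

Step 4. The cross-conjugated, hindered boron enolate and the ortho-substituted, electron-rich aldehyde may give low conversion or eroded diastereoselectivity. The fallback drops the auxiliary and sets out from 5: the dianion (LDA, 2.2 equiv, THF, −78 °C) is added to 2 to give the racemic hydroxy acid F2 as a syn/anti mixture. The acid conditions of step 6 turn all isomers into the racemic trans diacid F3. F3 is resolved by fractional crystallisation of its salt with 1-phenylethylamine (as a single enantiomer, whichever gives the less soluble (1R,2R) salt; checked by chiral HPLC), which comes back to the route at 13.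

Step 6. The cation next to a free carboxylic acid may fragment (decarboxylative elimination) or lose a proton to the achiral dibenzylidene succinate, whose slow re-cyclisation would give racemate; tert-butylation of the electron-rich ring is also possible. The fallback changes the order of events and sets out from 9: BF3·OEt2 (CH2Cl2, −40 → 0 °C) cyclises the imide, which has no free β-carboxyl, while keeping the ketal and tert-butyl ester, giving the cyclised imide F4. LiOH/H2O2 (THF/H2O, 0 °C) then removes the auxiliary while the catechol is still masked, which comes back to the route at 12; aqueous TFA as in the second stage of step 6 gives 13.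

Further compounds
F1 | step 7 | (1R,2R)-6,7-dimethoxy-1-(4-methoxy-5,6-dioxocyclohexa-1,3-dien-1-yl)-1,2-dihydronaphthalene-2,3-dicarboxylic acid (o-quinone) | O=C(O)C1=Cc2cc(OC)c(OC)cc2[C@H](C2=CC=C(OC)C(=O)C2=O)[C@H]1C(=O)O
F2 | step 4 | racemic 2-[(E)-1-(tert-butoxycarbonyl)-2-(3,4-dimethoxyphenyl)ethenyl]-3-hydroxy-3-(7-methoxy-2,2-diphenyl-1,3-benzodioxol-4-yl)propanoic acid (syn/anti mixture, C2 and C3 not defined) | COc1ccc(/C=C(\C(C(O)c2ccc(OC)c3OC(c4ccccc4)(c5ccccc5)Oc23)C(=O)O)C(=O)OC(C)(C)C)cc1OC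
F3 | step 4 | racemic trans-(1RS,2RS)-1-(2,3-dihydroxy-4-methoxyphenyl)-6,7-dimethoxy-1,2-dihydronaphthalene-2,3-dicarboxylic acid | O=C(O)C1=Cc2cc(OC)c(OC)cc2[C@H](c2ccc(OC)c(O)c2O)[C@H]1C(=O)O.O=C(O)C1=Cc2cc(OC)c(OC)cc2[C@@H](c2ccc(OC)c(O)c2O)[C@@H]1C(=O)O
F4 | step 6 | tert-butyl (3R,4R)-3-{[(4S)-4-benzyl-2-oxo-1,3-oxazolidin-3-yl]carbonyl}-6,7-dimethoxy-4-(7-methoxy-2,2-diphenyl-1,3-benzodioxol-4-yl)-3,4-dihydronaphthalene-2-carboxylate | CC(C)(C)OC(=O)C1=Cc2cc(OC)c(OC)cc2[C@H](c2ccc(OC)c3OC(c4ccccc4)(c5ccccc5)Oc23)[C@H]1C(=O)N1[C@@H](Cc2ccccc2)COC1=O
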